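**Assumption:** the target has no stereocentre and no hindered axis (the C2–C1' bond rotates freely). It is achiral, so there is no enantiomer to select, and the route makes exactly the given SMILES.

## Retrosynthetic overview
1. C5–OH ⇒ C5–H: the phenol oxygen goes in last, by C4-carbonyl-directed C–H oxygenation of 3,7,8,2'-tetramethoxyflavone 6 (key C–O bond, new step).
2. 3-OMe ⇒ 3-OH: O-methylation of flavonol 5, whose only acidic OH is the one at C3.
3. Ring C ⇒ chalcone 3: Algar–Flynn–Oyamada closure makes O1–C2 and C3–O in one flask. It is dependable because ring A has no 6'-substituent at that stage.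
4. Chalcone 3 ⇒ acetophenone 1 + aldehyde 2 (Claisen–Schmidt), both inexpensive catalogue compounds. Rings A and B are bought, and ring C is the only ring formed (step 1).

## Route

Step 1
Reactants: 1 1-(2-hydroxy-3,4-dimethoxyphenyl)ethan-1-one; 2 2-methoxybenzaldehyde
Product: 5 3-hydroxy-7,8-dimethoxy-2-(2-methoxyphenyl)-4H-chromen-4-one, via chalcone 3 (not isolated), via trans-dihydroflavonol 4 (not isolated)
Conditions: NaOH (5 M aq, 4 equiv), EtOH, rt, 16 h; then 30% H2O2 (5 equiv), 0 °C to rt, 3 h; 2 M HCl, filter
Reagents that add atoms: hydrogen peroxide, OO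
Why: Claisen–Schmidt condensation gives the (E)-chalcone 3, and under Algar–Flynn–Oyamada conditions its phenoxide adds to the β-carbon (O1–C2), the enolate is hydroxylated by H2O2 (C3–O) to trans-4, and more alkaline H2O2 dehydrogenates 4 to the flavonol, a course not diverted to an aurone because the chalcone has no 6'-substituent; the two transient stereocentres of 4 are erased, so none needs control.

Step 2
Reactants: 5 3-hydroxy-7,8-dimethoxy-2-(2-methoxyphenyl)-4H-chromen-4-one
Product: 6 3,7,8-trimethoxy-2-(2-methoxyphenyl)-4H-chromen-4-one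
Conditions: MeI (1.5 equiv), K2CO3 (2 equiv), acetone, reflux, 6 h
Reagents that add atoms: iodomethane, CI
Why: Williamson-type O-methylation (SN2 on MeI) of the only acidic OH in 5, the enolic 3-OH, which also removes the 3-O/4-O chelating site that would bind the metal catalyst of step 3; no stereocentre is formed.

Step 3
Reactants: 6 3,7,8-trimethoxy-2-(2-methoxyphenyl)-4H-chromen-4-one
Product: 8 5-hydroxy-3,7,8-trimethoxy-2-(2-methoxyphenyl)-4H-chromen-4-one, via C5 pinacol boronate 7 (not isolated)
Conditions: [Ir(OMe)(cod)]2 (2.5 mol %), P[3,5-(CF3)2C6H3]3 (10 mol %), B2pin2 (1.3 equiv), cyclopentyl methyl ether, 100 °C, 16 h; then NaBO3·4H2O (4 equiv), THF/H2O 1:1, rt, 2 h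
Reagents that add atoms: bis(pinacolato)diboron, CC1(C)OB(OC1(C)C)B1OC(C)(C)C(C)(C)O1 (the boryl group of 7); sodium perborate tetrahydrate, O.O.O.O.[Na+].[O-]OB=O (the C5 oxygen of 8)
Why: Proposed new method: one-flask C5–H hydroxylation of a flavone by carbonyl-directed borylation and oxidation, not yet shown on the chromone nucleus; the monophosphine species LIr(Bpin)3 (trivalent iridium) keeps two free sites, the Lewis-basic, ring-locked C4=O takes one and so holds only the peri C5–H at the other, oxidative addition (pentavalent iridium, five-membered iridacycle) and C–B reductive elimination give 7 (stabilised by a C=O→B contact), and perborate adds to boron and triggers the 1,2-aryl shift from B to O that makes the C5–O bond at exactly that carbon, under conditions too mild to oxidise the resulting 4-methoxyphenol unit to the 5,8-quinone; closest known reaction type is ester- and ketone-directed ortho C–H borylation of simple benzoates and aryl ketones with [Ir(OMe)(cod)]2 and electron-poor monodentate ligands, followed by standard boronate oxidation; no stereocentre is formed.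

## Compound list
1 | 1-(2-hydroxy-3,4-dimethoxyphenyl)ethan-1-one (2'-hydroxy-3',4'-dimethoxyacetophenone) | CC(=O)c1ccc(OC)c(OC)c1O | starting material
2 | 2-methoxybenzaldehyde | COc1ccccc1C=O | starting material
3 | (E)-1-(2-hydroxy-3,4-dimethoxyphenyl)-3-(2-methoxyphenyl)prop-2-en-1-one | COc1ccccc1/C=C/C(=O)c1ccc(OC)c(OC)c1O | intermediate
4 | trans-3-hydroxy-7,8-dimethoxy-2-(2-methoxyphenyl)chroman-4-one (racemic; the 2R,3R enantiomer is drawn) | COc1ccccc1[C@H]1Oc2c(OC)c(OC)ccc2C(=O)[C@@H]1O | intermediate
5 | 3-hydroxy-7,8-dimethoxy-2-(2-methoxyphenyl)-4H-chromen-4-one | COc1ccccc1-c1oc2c(OC)c(OC)ccc2c(=O)c1O | intermediate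
6 | 3,7,8-trimethoxy-2-(2-methoxyphenyl)-4H-chromen-4-one (3,7,8,2'-tetramethoxyflavone) | COc1ccccc1-c1oc2c(OC)c(OC)ccc2c(=O)c1OC | intermediate
7 | 3,7,8-trimethoxy-2-(2-methoxyphenyl)-5-(4,4,5,5-tetramethyl-1,3,2-dioxaborolan-2-yl)-4H-chromen-4-one | COc1ccccc1-c1oc2c(OC)c(OC)cc(B3OC(C)(C)C(C)(C)O3)c2c(=O)c1OC | intermediate
8 | 5-hydroxy-3,7,8-trimethoxy-2-(2-methoxyphenyl)-4H-chromen-4-one (5-hydroxy-3,7,8,2'-tetramethoxyflavone, achiral) | COc1ccccc1-c1oc2c(OC)c(OC)cc(O)c2c(=O)c1OC | target

**Total step count:** 3. **Longest linear sequence:** 3.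

## Steps most likely to fail

**Step 3 (the proposed new step).**
- Risks: undirected borylation at the open C4'/C5' positions of ring B, reversible two-point binding of iridium by the 3-OMe/C4=O pair, and slow turnover.
- The fallback sets out from 6 and comes back at 8. It uses the known carbonyl-directed, ruthenium-catalysed C5–H oxygenation of flavones, in which the C–O bond forms directly at the metal and no boron is involved.
- Treating 6 with [RuCl2(p-cymene)]2 (5 mol %, divalent ruthenium precatalyst) and PhI(OCOCF3)2 (2 equiv) in CF3CO2H/(CF3CO)2O at 80 °C gives 3,7,8-trimethoxy-2-(2-methoxyphenyl)-4-oxo-4H-chromen-5-yl trifluoroacetate F1.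
- In F1 the new oxygen stays acylated and so is protected from over-oxidation. Stirring with aqueous NaHCO3/MeOH hydrolyses F1 to 8.

**Step 1.**
- Risks: a moderate yield from the ortho-substituted ring B, some aurone, and incomplete oxidation of 4.
- The fallback sets out from 1 and comes back at 5. It builds ring C first without the C3 oxygen and adds that oxygen afterwards.
- The dianion of 1 (LiN(SiMe3)2, 3.2 equiv, THF, −78 °C) is C-acylated with 2-methoxybenzoyl chloride to 1-(2-hydroxy-3,4-dimethoxyphenyl)-3-(2-methoxyphenyl)propane-1,3-dione F2.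
- Catalytic H2SO4 in AcOH at 100 °C cyclodehydrates it to 7,8-dimethoxy-2-(2-methoxyphenyl)-4H-chromen-4-one F3.
- Dimethyldioxirane (acetone/CH2Cl2, 0 °C) gives 2,3-epoxy-7,8-dimethoxy-2-(2-methoxyphenyl)chroman-4-one F4.
- A trace of p-TsOH isomerises F4 to flavonol 5.

**Step 2.**
- Risk: slow alkylation of the hydrogen-bonded 3-OH, which is crowded by the twisted 2-methoxyphenyl group.
- The fallback sets out from 5 and comes back at 6. It activates the methyl donor instead of the flavonol: Mitsunobu etherification with MeOH (3 equiv), PPh3 and diisopropyl azodicarboxylate in THF, 0 °C to rt. The acidic enol is alkylated by the methoxyphosphonium ion.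
- No new compound is made (F0).

## Further compounds
F1 | step 3 | 3,7,8-trimethoxy-2-(2-methoxyphenyl)-4-oxo-4H-chromen-5-yl trifluoroacetate | COc1ccccc1-c1oc2c(OC)c(OC)cc(OC(=O)C(F)(F)F)c2c(=O)c1OC
F2 | step 1 | 1-(2-hydroxy-3,4-dimethoxyphenyl)-3-(2-methoxyphenyl)propane-1,3-dione | COc1ccccc1C(=O)CC(=O)c1ccc(OC)c(OC)c1O
F3 | step 1 | 7,8-dimethoxy-2-(2-methoxyphenyl)-4H-chromen-4-one | COc1ccccc1-c1cc(=O)c2ccc(OC)c(OC)c2o1
F4 | step 1 | 2,3-epoxy-7,8-dimethoxy-2-(2-methoxyphenyl)chroman-4-one (racemic, cis-fused oxirane, one enantiomer drawn) | COc1ccccc1[C@@]12Oc3c(OC)c(OC)ccc3C(=O)[C@@H]1O2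
F0 | step 2 | none | none
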